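**Strategy.** The synthesis rests on disconnecting the C4a–C5 bond of the chromone. Ring A (C4a, C5, C6, C7, C8, C8a) is oxygenated at every second carbon (C5, C7, C8a), the signature of a polyketide, so it is grown onto a preformed 4-pyranone that becomes the heterocyclic ring (O1, C2, C3, C4, C4a, C8a). One operation, a magnesium-templated Claisen condensation, joins pyranone C3 to a side-arm ester carbon and aromatizes the new carbocycle to the 5,7-dihydroxychromone. Its precursor is a 2,6-disubstituted 4-pyranone carrying a CH2COCH2CO2Me arm on one side and, on the other, the complete (S)-configured chain, already at the ester oxidation level as a silyl-protected β-hydroxy tert-butyl ester.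

Key step: step 8

Remark: the chain terminus is carried as a tert-butyl ester and the carbinol as a silyl ether, so no redox steps follow ring formation. Partial ester exchange to methyl or loss of the silyl group in step 8 would be harmless, because step 10 converts every such variant into the target.

Step 1
Reactants: 1 4-chlorobutanoyl chloride; 2 Meldrum's acid
Product: 4 tert-butyl 6-chloro-3-oxohexanoate, via acyl Meldrum's acid 3 (not isolated)
Conditions: pyridine, CH2Cl2, 0 °C to rt; dilute HCl wash, concentrate; then t-BuOH (3 equiv), toluene, 85 °C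
Reagents that add atoms: tert-butanol, CC(C)(C)O
Why: C-acylation of Meldrum's acid followed by thermal fragmentation of the adduct to an acylketene that tert-butanol traps (Oikawa–Yonemitsu β-keto ester synthesis) should give the keto ester, the primary chloride being inert under these non-basic conditions.

Step 2
Reactants: 4 tert-butyl 6-chloro-3-oxohexanoate
Product: 5 tert-butyl (3S)-6-chloro-3-hydroxyhexanoate
Conditions: H2 (4 atm), RuCl2[(S)-BINAP] (0.5 mol %), MeOH, 50 °C
Reagents that add atoms: none
Why: Noyori asymmetric hydrogenation, in which the β-keto ester chelates ruthenium and the (S)-BINAP ligand directs hydride to the ketone face that gives the (S)-carbinol, the same sense in which it gives (S)-3-hydroxybutanoates from acetoacetates, since the chloropropyl group ranks below CH2CO2t-Bu exactly as methyl does.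

Step 3
Reactants: 5 tert-butyl (3S)-6-chloro-3-hydroxyhexanoate
Product: 6 tert-butyl (3S)-3-[(tert-butyldimethylsilyl)oxy]-6-chlorohexanoate
Conditions: TBSCl, imidazole, DMF, rt
Reagents that add atoms: tert-butyldimethylsilyl chloride, CC(C)(C)[Si](C)(C)Cl
Why: Standard silylation of a secondary alcohol (Corey conditions) masks the hydroxyl against the bases of steps 5 to 9 and prevents its cyclization onto the halide, without touching the stereocenter.

Step 4
Reactants: 6 tert-butyl (3S)-3-[(tert-butyldimethylsilyl)oxy]-6-chlorohexanoate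
Product: 7 tert-butyl (3S)-3-[(tert-butyldimethylsilyl)oxy]-6-iodohexanoate
Conditions: NaI, acetone, reflux
Reagents that add atoms: sodium iodide, [Na+].[I-]
Why: Finkelstein halide exchange at the primary carbon, driven by precipitation of NaCl, should provide the more reactive electrophile needed for the alkylation.

Step 5
Reactants: 8 2,6-dimethyl-4H-pyran-4-one (3 equiv); 7 tert-butyl (3S)-3-[(tert-butyldimethylsilyl)oxy]-6-iodohexanoate
Product: 9 tert-butyl (3S)-3-[(tert-butyldimethylsilyl)oxy]-7-(6-methyl-4-oxo-4H-pyran-2-yl)heptanoate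
Conditions: LiN(i-Pr)2 (2.8 equiv), THF, −78 °C; then 7, DMPU, −78 to −30 °C
Reagents that add atoms: none
Why: Lateral (vinylogous) deprotonation of a pyranone methyl group gives an extended enolate that should undergo SN2 C-alkylation at the exocyclic carbon with the primary iodide, excess pyranone suppressing double alkylation and the hindered tert-butyl ester resisting attack at low temperature.

Step 6
Reactants: 9 tert-butyl (3S)-3-[(tert-butyldimethylsilyl)oxy]-7-(6-methyl-4-oxo-4H-pyran-2-yl)heptanoate
Product: 10 {6-[(5S)-7-tert-butoxy-5-[(tert-butyldimethylsilyl)oxy]-7-oxoheptyl]-4-oxo-4H-pyran-2-yl}acetic acid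
Conditions: LiN(SiMe3)2 (1.1 equiv), THF, −78 °C; dry CO2, −78 to −40 °C; cold 0.5 M HCl to pH 3
Reagents that add atoms: carbon dioxide, O=C=O
Why: Kinetic lateral lithiation should occur at the remaining methyl group in preference to the more hindered chain methylene and the carbanion is trapped by CO2 (lateral metalation–carboxylation), the resulting lithium carboxylate being too weakly acidic to quench unreacted anion, so one equivalent of base suffices and the far less acidic tert-butyl ester is left alone.

Step 7
Reactants: 10 {6-[(5S)-7-tert-butoxy-5-[(tert-butyldimethylsilyl)oxy]-7-oxoheptyl]-4-oxo-4H-pyran-2-yl}acetic acid; 11 potassium methyl malonate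
Product: 13 tert-butyl (3S)-3-[(tert-butyldimethylsilyl)oxy]-7-[6-(4-methoxy-2,4-dioxobutyl)-4-oxo-4H-pyran-2-yl]heptanoate, via acyl imidazolide 12 (not isolated)
Conditions: CDI, THF, rt; then 11, MgCl2, Et3N, MeCN–THF, rt to 40 °C; cold 0.5 M HCl work-up
Reagents that add atoms: 1,1'-carbonyldiimidazole, O=C(n1ccnc1)n1ccnc1 (supplies the imidazolyl group of 12 only)
Why: Masamune–Brooks homologation, in which the imidazolide C-acylates the magnesium enolate of the malonate half ester and the adduct loses CO2, should give the β-keto ester under near-neutral conditions that spare the silyl ether and the tert-butyl ester.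

Step 8
Reactants: 13 tert-butyl (3S)-3-[(tert-butyldimethylsilyl)oxy]-7-[6-(4-methoxy-2,4-dioxobutyl)-4-oxo-4H-pyran-2-yl]heptanoate
Product: 14 tert-butyl (3S)-3-[(tert-butyldimethylsilyl)oxy]-7-(5,7-dihydroxy-4-oxo-4H-chromen-2-yl)heptanoate
Conditions: Mg(OMe)2 (6 equiv), MeOH, rt to 65 °C; cold 0.5 M HCl work-up
Reagents that add atoms: none
Why: Mg(OMe)2 holds the β-keto ester as a magnesium chelate and, by reversible proton transfer in methanol, makes available the vinylogous enolate of the CH2 group between pyranone C2 and the ketone, in which negative charge is shared by pyranone C3 and the ring carbonyl oxygen. C3 (the future C4a) adds to the magnesium-activated methyl ester carbonyl (the future C5) and methoxide is expelled, an intramolecular Claisen (Dieckmann-type) C-acylation that forms the C4a–C5 bond. Ring A closes in a 6-exo-trig mode (enolexo with respect to the pyranone enolate), and the cyclohexenedione so formed should tautomerize at once to the 5,7-dihydroxy arene, whose chelated magnesium 5-phenoxide makes the closure irreversible. The closest known reaction type is the magnesium methoxide-mediated biomimetic Claisen cyclization of 3,5,7-triketo esters and of pyranone-masked polyketo esters to acylphloroglucinols and benzo-fused 4-pyranones. No stereocenter is created, and the side-chain carbinol carbon, β to the ester and not enolizable, cannot be scrambled. The step needs C-acylation at C3 to win over aldol (resorcinol-mode) closure and over reaction at the second ester; the substrate secures this because an aldol onto ring carbonyl C4 would require a bridged ring and meets only a weakly electrophilic vinylogous ester, and because only the methyl ester, not the distant and hindered tert-butyl ester, lies within six-membered reach of C3.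

Step 9
Reactants: 14 tert-butyl (3S)-3-[(tert-butyldimethylsilyl)oxy]-7-(5,7-dihydroxy-4-oxo-4H-chromen-2-yl)heptanoate
Product: 15 tert-butyl (3S)-3-[(tert-butyldimethylsilyl)oxy]-7-(5,7-dimethoxy-4-oxo-4H-chromen-2-yl)heptanoate
Conditions: Me2SO4 (excess), K2CO3, acetone, reflux; aq. NH3 quench
Reagents that add atoms: dimethyl sulfate, COS(=O)(=O)OC
Why: Williamson O-methylation should take the acidic 7-OH first and, with excess reagent and prolonged heating, the hydrogen-bonded 5-OH as well, while the silyl ether and tert-butyl ester are inert to carbonate.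

Step 10
Reactants: 15 tert-butyl (3S)-3-[(tert-butyldimethylsilyl)oxy]-7-(5,7-dimethoxy-4-oxo-4H-chromen-2-yl)heptanoate
Product: 18 methyl (3S)-7-(5,7-dimethoxy-4-oxo-4H-chromen-2-yl)-3-hydroxyheptanoate (penithochromone Q), via hydroxy tert-butyl ester 16 (not isolated), via hydroxy acid 17 (not isolated)
Conditions: HCl (1.25 M in MeOH), 40 °C
Reagents that add atoms: methanol, CO
Why: Acidic methanolysis should remove the silyl ether and ionize the tert-butyl ester to the acid, which Fischer esterification in the methanol solvent converts into the methyl ester, the carbinol stereocenter, aryl methyl ethers and chromone all being stable to these conditions.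

**Compound list**

1 | 4-chlorobutanoyl chloride | ClCCCC(=O)Cl | starting material
2 | Meldrum's acid (2,2-dimethyl-1,3-dioxane-4,6-dione) | CC1(C)OC(=O)CC(=O)O1 | starting material
3 | 5-(4-chloro-1-hydroxybutylidene)-2,2-dimethyl-1,3-dioxane-4,6-dione | CC1(C)OC(=O)C(=C(O)CCCCl)C(=O)O1 | intermediate (not isolated)
4 | tert-butyl 6-chloro-3-oxohexanoate | CC(C)(C)OC(=O)CC(=O)CCCCl | intermediate
5 | tert-butyl (3S)-6-chloro-3-hydroxyhexanoate | CC(C)(C)OC(=O)C[C@@H](O)CCCCl | intermediate
6 | tert-butyl (3S)-3-[(tert-butyldimethylsilyl)oxy]-6-chlorohexanoate | CC(C)(C)OC(=O)C[C@@H](O[Si](C)(C)C(C)(C)C)CCCCl | intermediate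
7 | tert-butyl (3S)-3-[(tert-butyldimethylsilyl)oxy]-6-iodohexanoate | CC(C)(C)OC(=O)C[C@@H](O[Si](C)(C)C(C)(C)C)CCCI | intermediate
8 | 2,6-dimethyl-4H-pyran-4-one | Cc1cc(=O)cc(C)o1 | starting material
9 | tert-butyl (3S)-3-[(tert-butyldimethylsilyl)oxy]-7-(6-methyl-4-oxo-4H-pyran-2-yl)heptanoate | CC(C)(C)OC(=O)C[C@@H](O[Si](C)(C)C(C)(C)C)CCCCc1cc(=O)cc(C)o1 | intermediate
10 | {6-[(5S)-7-tert-butoxy-5-[(tert-butyldimethylsilyl)oxy]-7-oxoheptyl]-4-oxo-4H-pyran-2-yl}acetic acid | CC(C)(C)OC(=O)C[C@@H](O[Si](C)(C)C(C)(C)C)CCCCc1cc(=O)cc(CC(=O)O)o1 | intermediate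
11 | potassium methyl malonate (potassium 3-methoxy-3-oxopropanoate) | COC(=O)CC(=O)[O-].[K+] | starting material
12 | tert-butyl (3S)-3-[(tert-butyldimethylsilyl)oxy]-7-{6-[2-(1H-imidazol-1-yl)-2-oxoethyl]-4-oxo-4H-pyran-2-yl}heptanoate | CC(C)(C)OC(=O)C[C@@H](O[Si](C)(C)C(C)(C)C)CCCCc1cc(=O)cc(CC(=O)n2ccnc2)o1 | intermediate (not isolated)
13 | tert-butyl (3S)-3-[(tert-butyldimethylsilyl)oxy]-7-[6-(4-methoxy-2,4-dioxobutyl)-4-oxo-4H-pyran-2-yl]heptanoate | CC(C)(C)OC(=O)C[C@@H](O[Si](C)(C)C(C)(C)C)CCCCc1cc(=O)cc(CC(=O)CC(=O)OC)o1 | intermediate (key-step precursor)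
14 | tert-butyl (3S)-3-[(tert-butyldimethylsilyl)oxy]-7-(5,7-dihydroxy-4-oxo-4H-chromen-2-yl)heptanoate | CC(C)(C)OC(=O)C[C@@H](O[Si](C)(C)C(C)(C)C)CCCCc1cc(=O)c2c(O)cc(O)cc2o1 | intermediate (key-step product)
15 | tert-butyl (3S)-3-[(tert-butyldimethylsilyl)oxy]-7-(5,7-dimethoxy-4-oxo-4H-chromen-2-yl)heptanoate | CC(C)(C)OC(=O)C[C@@H](O[Si](C)(C)C(C)(C)C)CCCCc1cc(=O)c2c(OC)cc(OC)cc2o1 | intermediate
16 | tert-butyl (3S)-7-(5,7-dimethoxy-4-oxo-4H-chromen-2-yl)-3-hydroxyheptanoate | CC(C)(C)OC(=O)C[C@@H](O)CCCCc1cc(=O)c2c(OC)cc(OC)cc2o1 | intermediate (not isolated)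
17 | (3S)-7-(5,7-dimethoxy-4-oxo-4H-chromen-2-yl)-3-hydroxyheptanoic acid | OC(=O)C[C@@H](O)CCCCc1cc(=O)c2c(OC)cc(OC)cc2o1 | intermediate (not isolated)
18 | methyl (3S)-7-(5,7-dimethoxy-4-oxo-4H-chromen-2-yl)-3-hydroxyheptanoate (penithochromone Q) | COC(=O)C[C@@H](O)CCCCc1cc(=O)c2c(OC)cc(OC)cc2o1 | target

**Step count.** Total: 10 steps. Longest linear sequence: 10 steps (1 → 4 → 5 → 6 → 7 → 9 → 10 → 13 → 14 → 15 → 18); 2,6-dimethyl-4H-pyran-4-one 8 enters at step 5 and potassium methyl malonate 11 at step 7.

**Steps most likely to fail**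

1. Step 8. The closure could be diverted by methoxide opening of the pyranone followed by aldol-type (resorcinol-mode) cyclization, or the chelated β-keto ester could simply fail to react at C3. In that case ring A would be bought instead of built. Commercial 1-(2-hydroxy-4,6-dimethoxyphenyl)ethanone is condensed with ethyl acetate (NaH, THF, reflux) to 1-(2-hydroxy-4,6-dimethoxyphenyl)butane-1,3-dione F1. Cyclodehydration (cat. H2SO4, AcOH, 100 °C) gives 5,7-dimethoxy-2-methyl-4H-chromen-4-one F2. Lateral lithiation of F2 (LiN(i-Pr)2, THF, −78 °C) and alkylation with iodide 7 should give 15 directly. This fallback sets out from 7 and returns to the route at 15, which then enters step 10.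

2. Step 6. Deprotonation could occur partly at the chain methylene instead of the methyl group, or the pyranylacetic acid could lose CO2 during isolation. The alternative fixes the site of reaction by dianion logic. The lithium anion of 8 (used in excess, LiN(SiMe3)2, THF, −78 °C) is acylated with allyl chloroformate to prop-2-en-1-yl (6-methyl-4-oxo-4H-pyran-2-yl)acetate F3. Its dianion (LiN(i-Pr)2, 2.1 equiv, THF, −78 to −30 °C) should react with iodide 7 at the last-formed, less stabilized lateral carbanion of the methyl group, giving tert-butyl (3S)-3-[(tert-butyldimethylsilyl)oxy]-7-{4-oxo-6-[2-oxo-2-(prop-2-en-1-yloxy)ethyl]-4H-pyran-2-yl}heptanoate F4. Pd(PPh3)4 and morpholine (THF, rt) then remove the allyl group under neutral conditions, and cold acidification gives 10, which is taken at once into step 7. This fallback sets out from 8 and 7 and returns at 10.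

3. Step 7. The acyl imidazolide, whose methylene is activated by the pyranone, could enolize and self-condense before the magnesium malonate attacks it. The alternative passes through an acylketene. Acid 10 is coupled with Meldrum's acid 2 (DCC, DMAP, CH2Cl2, 0 °C) to tert-butyl (3S)-3-[(tert-butyldimethylsilyl)oxy]-7-{6-[2-(2,2-dimethyl-4,6-dioxo-1,3-dioxan-5-ylidene)-2-hydroxyethyl]-4-oxo-4H-pyran-2-yl}heptanoate F5. Heating F5 in methanol (65 °C) should expel acetone and CO2 and deliver 13. This fallback sets out from 10 and returns at 13.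

Further compounds
F1 | step 8 | 1-(2-hydroxy-4,6-dimethoxyphenyl)butane-1,3-dione | CC(=O)CC(=O)c1c(O)cc(OC)cc1OC
F2 | step 8 | 5,7-dimethoxy-2-methyl-4H-chromen-4-one | Cc1cc(=O)c2c(OC)cc(OC)cc2o1
F3 | step 6 | prop-2-en-1-yl (6-methyl-4-oxo-4H-pyran-2-yl)acetate | C=CCOC(=O)Cc1cc(=O)cc(C)o1
F4 | step 6 | tert-butyl (3S)-3-[(tert-butyldimethylsilyl)oxy]-7-{4-oxo-6-[2-oxo-2-(prop-2-en-1-yloxy)ethyl]-4H-pyran-2-yl}heptanoate | CC(C)(C)OC(=O)C[C@@H](O[Si](C)(C)C(C)(C)C)CCCCc1cc(=O)cc(CC(=O)OCC=C)o1
F5 | step 7 | tert-butyl (3S)-3-[(tert-butyldimethylsilyl)oxy]-7-{6-[2-(2,2-dimethyl-4,6-dioxo-1,3-dioxan-5-ylidene)-2-hydroxyethyl]-4-oxo-4H-pyran-2-yl}heptanoate | CC(C)(C)OC(=O)C[C@@H](O[Si](C)(C)C(C)(C)C)CCCCc1cc(=O)cc(CC(O)=C2C(=O)OC(C)(C)OC2=O)o1
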